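The C40 polyene is cut at the central C15=C15′ bond (Wittig, C20 + C20) and at the ester, so that the only real risk is C3 of ring A, the acylated ring. In the target's 5,6-ene ring, C3 lies between two near-equivalent methylenes, C2 and C4. In the 4,5-ene (α-ionone) isomer the same carbon can be an enone carbonyl flanked by vinylic C4 and by the C2 methylene next to quaternary C1. An oxazaborolidine-catalysed reduction of racemic 3-oxo-α-ionone ethylene ketal uses that difference to set C3 in one operation; base later moves the alkene into conjugation and erases C6.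

Key step: step 3

Remark: carotenoid numbering is used for every intermediate (ring A: C1 gem-dimethyl, C3 oxygen-bearing, C5 methyl-bearing, C6 chain-bearing); α-ionone is used as the racemate, and the (R)-oxazaborolidine is assumed to give the 3S carbinol by analogy with cyclohex-2-enones, whose vinylic flank acts as the large group.

Step 1
Reactants: 1 (±)-α-ionone
Product: 2 (±)-α-ionone ethylene ketal
Conditions: HOCH2CH2OH, HC(OMe)3, p-TsOH (cat.), CH2Cl2, rt; Et3N quench
Reagents that add atoms: ethylene glycol, OCCO
Why: Acid-catalysed ketalisation (dioxolane formation) with the orthoformate as water scavenger should proceed at room temperature on the unhindered C9 methyl ketone, and acid this mild should leave the C4=C5 and C7=C8 alkenes where they are.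

Step 2
Reactants: 2 (±)-α-ionone ethylene ketal
Product: 3 (±)-3-oxo-α-ionone ethylene ketal
Conditions: t-BuOOH (in decane), CuI (cat.), MeCN, 50 °C
Reagents that add atoms: tert-butyl hydroperoxide, CC(C)(C)OO
Why: Copper-catalysed allylic oxidation with t-BuOOH (Kharasch–Sosnovsky-type radical chain) should abstract hydrogen from the secondary allylic C3 methylene, trap the allyl radical at its less hindered C3 end as the mixed peroxide and collapse this to the enone (Kornblum–DeLaMare), while C6–H is shielded by the gem-dimethyl group and the side chain and the non-acidic medium spares the ketal.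

Step 3
Reactants: 3 (±)-3-oxo-α-ionone ethylene ketal
Product: 5 (3S)-3-hydroxy-α-ionone ethylene ketal (both C6 epimers), via catechol borate ester 4 (not isolated)
Conditions: (R)-Me-CBS [(3aR)-1-methyl-3,3-diphenyltetrahydro-1H,3H-pyrrolo[1,2-c][1,3,2]oxazaborole] (0.15 equiv), catecholborane (1.8 equiv), toluene, −78 → −40 °C; MeOH quench, aqueous work-up
Reagents that add atoms: none
Why: Corey–Bakshi–Shibata reduction: catecholborane binds the nitrogen of the (R)-oxazaborolidine, the ring boron then coordinates the C3 carbonyl oxygen on the lone pair that faces the C2 methylene, and hydride passes from the nitrogen-bound borane to C3 through a six-membered chair-like array to give borate 4, which the work-up hydrolyses. The closest known reaction type is the oxazaborolidine-catalysed 1,2-reduction of cyclohex-2-enones, whose sp2 flank behaves as the large group; no ring is closed and no skeletal bond is made. The one new stereocentre, C3, is controlled by the catalyst: with the vinylic C4=C5 flank held away from the catalyst, the (R)-catalyst should deliver hydride to the face that gives the 3S carbinol. The step needs 1,2- over 1,4-reduction and ketone over alkene selectivity, which catecholborane at low temperature provides, and it needs discrimination of the two carbonyl flanks, which the substrate secures by the contrast between planar vinylic C4 and tetrahedral C2. Catalyst control must also outweigh the C6 centre of the racemate, which is plausible because C6 lies across the ring from C3 and is erased in step 5, so both C6 epimers of 5 converge on 7. The dioxolane keeps the C9 carbonyl out of the reduction.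

Step 4
Reactants: 5 (3S)-3-hydroxy-α-ionone ethylene ketal (both C6 epimers)
Product: 6 (3S)-3-hydroxy-α-ionone (both C6 epimers)
Conditions: pyridinium p-toluenesulfonate (cat.), acetone/H2O, rt
Reagents that add atoms: water, O
Why: Acid-catalysed ketal hydrolysis: the allylic dioxolane ionises to a vinyl-stabilised oxocarbenium ion under buffered pyridinium acid, which is too mild to ionise the secondary allylic C3 alcohol, so the C3 configuration should be untouched.

Step 5
Reactants: 6 (3S)-3-hydroxy-α-ionone (both C6 epimers)
Product: 7 (3R)-3-hydroxy-β-ionone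
Conditions: KOH, MeOH, 45 °C, Ar
Reagents that add atoms: none
Why: Base-mediated alkene isomerisation through the extended enolate: base removes the C6 hydrogen (γ to the C9 carbonyl and allylic to C4=C5) and reprotonation at C4 gives the conjugated dienone as the thermodynamic product, which erases the C6 stereocentre, while C3 has no acidic hydrogen and keeps its geometry, its descriptor becoming R only because C2 now outranks C4.

Step 6
Reactants: 7 (3R)-3-hydroxy-β-ionone
Product: 8 (3R,9E)-3-hydroxy-β-ionylideneacetonitrile
Conditions: (EtO)2P(O)CH2CN, NaH, THF, 0 °C → rt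
Reagents that add atoms: diethyl cyanomethylphosphonate, CCOP(=O)(CC#N)OCC
Why: Horner–Wadsworth–Emmons olefination of the methyl ketone with the preformed cyano-stabilised phosphonate anion, which is too weak a base to deprotonate the C3 hydroxyl, should favour the 9E alkene, and the minor 9Z isomer is removed by chromatography.

Step 7
Reactants: 8 (3R,9E)-3-hydroxy-β-ionylideneacetonitrile
Product: 10 (3R,9E)-3-hydroxy-β-ionylideneacetaldehyde, via aluminated aldimine 9 (not isolated)
Conditions: i-Bu2AlH (2.5 equiv), CH2Cl2, −78 → −40 °C; wet SiO2, 0 °C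
Reagents that add atoms: water, O
Why: Partial reduction of the nitrile with i-Bu2AlH stops at the N-aluminated aldimine (one equivalent is consumed by the hydroxyl), which wet silica hydrolyses to the aldehyde without touching the diene or C3.

Step 8
Reactants: 10 (3R,9E)-3-hydroxy-β-ionylideneacetaldehyde
Product: 11 (3R)-3-hydroxyretinonitrile (all-E)
Conditions: (EtO)2P(O)CH2C(CH3)=CHCN, n-BuLi (1.0 equiv per phosphonate), THF, −78 → 0 °C
Reagents that add atoms: diethyl [(2E)-3-cyano-2-methylprop-2-en-1-yl]phosphonate, CCOP(=O)(C/C(C)=C/C#N)OCC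
Why: Horner–Wadsworth–Emmons olefination with the C5 allylic phosphonate anion should form C11=C12 with E geometry and bring in the 13E unsaturated nitrile, any 13Z isomer being separated by chromatography.

Step 9
Reactants: 11 (3R)-3-hydroxyretinonitrile (all-E)
Product: 13 (3R)-3-hydroxyretinal (all-E), via aluminated retinylidene imine 12 (not isolated)
Conditions: i-Bu2AlH (2.5 equiv), CH2Cl2, −78 → −40 °C; wet SiO2, 0 °C; Ar, dim light
Reagents that add atoms: water, O
Why: Partial nitrile reduction with i-Bu2AlH as in step 7 gives the aluminated imine, whose mild hydrolysis on wet silica should release the polyenal without isomerising the tetraene.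

Step 10
Reactants: 14 retinyl acetate (all-E)
Product: 15 retinyltriphenylphosphonium bromide (all-E)
Conditions: PPh3·HBr, MeOH, rt, dark
Reagents that add atoms: triphenylphosphine hydrobromide, [Br-].c1ccccc1[PH+](c1ccccc1)c1ccccc1
Why: Acid-promoted SN1-type substitution: the allylic acetate ionises to the delocalised retinyl cation, which PPh3 should capture at the unhindered terminal C15 to give the phosphonium salt with the all-E pentaene retained.

Step 11
Reactants: 13 (3R)-3-hydroxyretinal (all-E); 15 retinyltriphenylphosphonium bromide (all-E)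
Product: 18 (3R)-β-cryptoxanthin (all-E), via retinylidene ylide 16 (not isolated), via 15Z-β-cryptoxanthin 17 (not isolated)
Conditions: NaOMe, MeOH/CH2Cl2, −10 °C → rt, Ar, dark; aqueous work-up; then heptane, reflux
Reagents that add atoms: none
Why: Wittig olefination of the semi-stabilised retinylidene ylide with the aldehyde forms C15=C15′ as an E/Z mixture, and heating should convert the thermally labile central 15Z isomer into the all-E polyene, the free C3 hydroxyl being inert to methoxide.

Step 12
Reactants: 18 (3R)-β-cryptoxanthin (all-E); 19 palmitoleic acid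
Product: 20 (3R)-β-cryptoxanthin palmitoleate (CNP0382087.1)
Conditions: DCC, DMAP (cat.), CH2Cl2, rt, Ar, dark
Reagents that add atoms: none
Why: Steglich esterification: the carbodiimide activates the acid and DMAP transfers the acyl group to the secondary C3 hydroxyl under neutral conditions, so the C3–O bond is not broken (retention) and neither the polyene nor the 9Z alkene of the acyl chain should be affected.

Compound list
1 | (±)-α-ionone, (3E)-4-(2,6,6-trimethylcyclohex-2-en-1-yl)but-3-en-2-one | CC(=O)/C=C/C1C(C)=CCCC1(C)C | starting material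
2 | (±)-α-ionone ethylene ketal, 2-methyl-2-[(E)-2-(2,6,6-trimethylcyclohex-2-en-1-yl)ethenyl]-1,3-dioxolane | CC1(OCCO1)/C=C/C1C(C)=CCCC1(C)C | intermediate
3 | (±)-3-oxo-α-ionone ethylene ketal, 3,5,5-trimethyl-4-[(E)-2-(2-methyl-1,3-dioxolan-2-yl)ethenyl]cyclohex-2-en-1-one | CC1(OCCO1)/C=C/C1C(C)=CC(=O)CC1(C)C | intermediate
4 | catechol borate ester of 5, 2-alkoxy-1,3,2-benzodioxaborole (3S, both C6 epimers) | CC1(OCCO1)/C=C/C1C(C)=C[C@@H](OB2Oc3ccccc3O2)CC1(C)C | intermediate (not isolated)
5 | (3S)-3-hydroxy-α-ionone ethylene ketal, both C6 epimers | CC1(OCCO1)/C=C/C1C(C)=C[C@@H](O)CC1(C)C | intermediate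
6 | (3S)-3-hydroxy-α-ionone, both C6 epimers | CC(=O)/C=C/C1C(C)=C[C@@H](O)CC1(C)C | intermediate
7 | (3R)-3-hydroxy-β-ionone, (3E)-4-[(4R)-4-hydroxy-2,6,6-trimethylcyclohex-1-en-1-yl]but-3-en-2-one | CC(=O)/C=C/C1=C(C)C[C@@H](O)CC1(C)C | intermediate
8 | (3R,9E)-3-hydroxy-β-ionylideneacetonitrile, (2E,4E)-5-[(4R)-4-hydroxy-2,6,6-trimethylcyclohex-1-en-1-yl]-3-methylpenta-2,4-dienenitrile | N#C/C=C(C)/C=C/C1=C(C)C[C@@H](O)CC1(C)C | intermediate
9 | N,O-bis(diisobutylaluminium) aldimine from 8 | CC(C)C[Al](CC(C)C)N=C/C=C(C)/C=C/C1=C(C)C[C@@H](O[Al](CC(C)C)CC(C)C)CC1(C)C | intermediate (not isolated)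
10 | (3R,9E)-3-hydroxy-β-ionylideneacetaldehyde, (2E,4E)-5-[(4R)-4-hydroxy-2,6,6-trimethylcyclohex-1-en-1-yl]-3-methylpenta-2,4-dienal | O=C/C=C(C)/C=C/C1=C(C)C[C@@H](O)CC1(C)C | intermediate
11 | (3R)-3-hydroxyretinonitrile, all-E | N#C/C=C(C)/C=C/C=C(C)/C=C/C1=C(C)C[C@@H](O)CC1(C)C | intermediate
12 | N,O-bis(diisobutylaluminium) retinylidene imine from 11 | CC(C)C[Al](CC(C)C)N=C/C=C(C)/C=C/C=C(C)/C=C/C1=C(C)C[C@@H](O[Al](CC(C)C)CC(C)C)CC1(C)C | intermediate (not isolated)
13 | (3R)-3-hydroxyretinal, all-E | O=C/C=C(C)/C=C/C=C(C)/C=C/C1=C(C)C[C@@H](O)CC1(C)C | intermediate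
14 | retinyl acetate, all-E | CC(=O)OC/C=C(C)/C=C/C=C(C)/C=C/C1=C(C)CCCC1(C)C | starting material
15 | retinyltriphenylphosphonium bromide, all-E | [Br-].c1ccccc1[P+](c1ccccc1)(c1ccccc1)C/C=C(C)/C=C/C=C(C)/C=C/C1=C(C)CCCC1(C)C | intermediate
16 | retinylidenetriphenylphosphorane (ylide) | c1ccccc1P(c1ccccc1)(c1ccccc1)=C/C=C(C)/C=C/C=C(C)/C=C/C1=C(C)CCCC1(C)C | intermediate (not isolated)
17 | (3R,15Z)-β-cryptoxanthin | O[C@@H]1CC(C)=C(/C=C/C(C)=C/C=C/C(C)=C/C=C\C=C(C)\C=C\C=C(C)\C=C\C2=C(C)CCCC2(C)C)C(C)(C)C1 | intermediate (not isolated)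
18 | (3R)-β-cryptoxanthin, all-E | O[C@@H]1CC(C)=C(/C=C/C(C)=C/C=C/C(C)=C/C=C/C=C(C)/C=C/C=C(C)/C=C/C2=C(C)CCCC2(C)C)C(C)(C)C1 | intermediate
19 | palmitoleic acid, (9Z)-hexadec-9-enoic acid | CCCCCC/C=C\CCCCCCCC(=O)O | starting material
20 | (3R)-β-cryptoxanthin palmitoleate, all-E polyene, 9Z acyl chain (CNP0382087.1) | CCCCCC/C=C\CCCCCCCC(=O)O[C@@H]1CC(C)=C(/C=C/C(C)=C/C=C/C(C)=C/C=C/C=C(C)/C=C/C=C(C)/C=C/C2=C(C)CCCC2(C)C)C(C)(C)C1 | target

Total step count: 12. Longest linear sequence: 11 steps (steps 1–9, 11 and 12, from α-ionone); step 10 is a one-step side branch.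

Steps most likely to fail

Step 3. The risk is poor facial discrimination: the C2 methylene carries the quaternary C1 and may not act as a clearly smaller flank than vinylic C4, and one C6 enantiomer of the racemate may be mismatched with the catalyst. Either effect would lower the enantiomeric purity at C3, and incomplete conversion would add a kinetic-resolution bias. The fallback replaces asymmetric induction by resolution; it sets out from 3 and comes back at 7. Luche reduction (NaBH4, CeCl3·7H2O, MeOH, −20 °C) gives racemic 3-hydroxy-α-ionone ethylene ketal F1, which is hydrolysed as in step 4 to racemic 3-hydroxy-α-ionone F2 and isomerised as in step 5 to racemic 3-hydroxy-β-ionone F3, now with C3 as its only stereocentre. Steglich acylation with (S)-2-methoxy-2-phenylacetic acid (DCC, DMAP, CH2Cl2) gives the diastereomeric esters (3R)-3-hydroxy-β-ionone (S)-O-methylmandelate F4 and (3S)-3-hydroxy-β-ionone (S)-O-methylmandelate F5, which are separated by chromatography or crystallisation. Methanolysis of F4 (K2CO3, MeOH, rt) returns 7.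

Step 11. The risk is loss of material through decomposition of the long conjugated ylide, base-induced degradation of the hydroxy polyenal, and incomplete convergence of the geometric isomers on heating. The fallback changes the disconnection to C15 + C25, forms C11=C12 instead of C15=C15′ and makes the hydroxylated half the ylide, so that 13 is not needed; it sets out from 7 and comes back at 18. Excess CH2=CHMgBr (THF, 0 °C) adds to the C9 ketone to give (3R)-3-hydroxy-vinyl-β-ionol F6 (both C9 epimers). PPh3·HBr in MeOH converts the tertiary allylic alcohol, with allylic transposition, into the (3R)-3-hydroxy-C15 phosphonium bromide F7. NaOMe in MeOH generates the C15 ylide F8, which is condensed with purchased β-apo-12′-carotenal (a specialty C25 aldehyde, O=C/C(C)=C/C=C/C=C(C)/C=C/C=C(C)/C=C/C1=C(C)CCCC1(C)C). The crude product, which contains (3R,11Z)-β-cryptoxanthin F9, is equilibrated in refluxing heptane to 18.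

Step 2. The risk is competing hydrogen abstraction at the doubly allylic C6–H or at the C5 methyl, over-oxidation, and ketal loss during a slow reaction. The fallback reverses the order of protection and oxidation and uses a non-peroxide oxidant; it sets out from 1 and comes back at 3. Free α-ionone is oxidised with the stoichiometric hexavalent chromium reagent CrO3·3,5-dimethylpyrazole (CH2Cl2, −20 °C) to (±)-3-oxo-α-ionone F10. The acyclic C9 methyl ketone, which is less hindered and less deactivated than the β,β-disubstituted ring enone, is then ketalised selectively with Me3SiOCH2CH2OSiMe3 and catalytic Me3SiOTf (CH2Cl2, −78 °C) to give 3.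

Further compounds
F1 | step 3 | racemic 3-hydroxy-α-ionone ethylene ketal (all stereoisomers) | CC1(OCCO1)/C=C/C1C(C)=CC(O)CC1(C)C
F2 | step 3 | racemic 3-hydroxy-α-ionone (all stereoisomers) | CC(=O)/C=C/C1C(C)=CC(O)CC1(C)C
F3 | step 3 | racemic 3-hydroxy-β-ionone | CC(=O)/C=C/C1=C(C)CC(O)CC1(C)C
F4 | step 3 | (3R)-3-hydroxy-β-ionone (S)-O-methylmandelate | CC(=O)/C=C/C1=C(C)C[C@@H](OC(=O)[C@@H](OC)c2ccccc2)CC1(C)C
F5 | step 3 | (3S)-3-hydroxy-β-ionone (S)-O-methylmandelate | CC(=O)/C=C/C1=C(C)C[C@H](OC(=O)[C@@H](OC)c2ccccc2)CC1(C)C
F6 | step 11 | (3R)-3-hydroxy-vinyl-β-ionol, both C9 epimers | C=CC(C)(O)/C=C/C1=C(C)C[C@@H](O)CC1(C)C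
F7 | step 11 | (3R)-3-hydroxy-C15 phosphonium bromide, [(2E,4E)-5-[(4R)-4-hydroxy-2,6,6-trimethylcyclohex-1-en-1-yl]-3-methylpenta-2,4-dienyl]triphenylphosphonium bromide | [Br-].c1ccccc1[P+](c1ccccc1)(c1ccccc1)C/C=C(C)/C=C/C1=C(C)C[C@@H](O)CC1(C)C
F8 | step 11 | C15 ylide from F7 | c1ccccc1P(c1ccccc1)(c1ccccc1)=C/C=C(C)/C=C/C1=C(C)C[C@@H](O)CC1(C)C
F9 | step 11 | (3R,11Z)-β-cryptoxanthin | O[C@@H]1CC(C)=C(/C=C/C(C)=C/C=C\C(C)=C\C=C\C=C(C)\C=C\C=C(C)\C=C\C2=C(C)CCCC2(C)C)C(C)(C)C1
F10 | step 2 | (±)-3-oxo-α-ionone | CC(=O)/C=C/C1C(C)=CC(=O)CC1(C)C
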